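**Retrosynthetic overview**

1. The target is reached from its 5‑O‑methoxymethyl ether with dilute acid; every other oxygen is already in its final state at that point.
2. The strategy rests on ring B, a 2‑methoxyhydroquinone (OH at C2' and C5', OMe at C4') bound to chromone C2 through C1', the carbon para to the methoxy group. C2'–C5' with their three oxygens map onto 3‑methoxycyclobutene‑1,2‑dione, and C6'/C1' onto a vinyl unit.
3. Ring B is formed last, by thermal ring expansion of a 4‑alkenyl‑4‑hydroxy‑3‑methoxycyclobutenone, which makes the C1'–C2' bond.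
4. The alkenylcyclobutenone comes from a palladium/copper thioether–stannane coupling (chromone C2–vinyl bond) of a 2‑methylthiochromone with a stannylvinyl carbinol. The carbinol comes from methyl semisquarate (from dimethyl squarate) and (E)‑2‑stannylvinyllithium.
5. Ring C of the thiochromone is closed from an α‑prenylated o‑hydroxyaryl ketone with CS2, then S‑methylated. Ring order: ring A bought, ring C (step 3), four‑membered ring bought, ring B (step 8).

Key step: step 8

Remark: the 5‑hydroxyl is carried as a methoxymethyl ether so that it can be freed with dilute acid at the end, and methyl semisquarate is assumed to be isolable and to take organolithiums at the carbonyl next to the methoxy‑bearing carbon, as its higher alkyl homologues do.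

**Route**

Step 1
Reactants: 1 1-(2,6-dihydroxy-4-methoxyphenyl)ethanone
Product: 2 1-[2-hydroxy-4-methoxy-6-(methoxymethoxy)phenyl]ethanone
Conditions: MOMCl (1.1 equiv), i-Pr2NEt, CH2Cl2, 0 °C to rt
Reagents that add atoms: chloromethyl methyl ether (MOMCl), COCCl
Why: Williamson-type O-alkylation to the methoxymethyl ether, in which the two hydroxyls are equivalent and, once one is etherified, the other is held in a hydrogen bond to the ketone and resists a second alkylation by one equivalent of reagent.

Step 2
Reactants: 2 1-[2-hydroxy-4-methoxy-6-(methoxymethoxy)phenyl]ethanone; 3 prenyl bromide (1-bromo-3-methylbut-2-ene)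
Product: 4 1-[2-hydroxy-4-methoxy-6-(methoxymethoxy)phenyl]-5-methylhex-4-en-1-one
Conditions: LiN(i-Pr)2 (2.2 equiv), THF, −78 to −20 °C; then 3 (0.95 equiv), −78 to 0 °C; aq. NH4Cl
Reagents that add atoms: none
Why: Enolate alkylation of a doubly deprotonated o-hydroxyacetophenone, in which the enolate carbon is far more nucleophilic than the chelated lithium phenoxide and takes up the allylic bromide by SN2 displacement at the former methyl carbon.

Step 3
Reactants: 4 1-[2-hydroxy-4-methoxy-6-(methoxymethoxy)phenyl]-5-methylhex-4-en-1-one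
Product: 6 4-hydroxy-7-methoxy-5-(methoxymethoxy)-3-(3-methylbut-2-enyl)chromene-2-thione, via oxodithioate 5 (not isolated)
Conditions: CS2 (1.5 equiv), KOt-Bu (3 equiv), THF, 0 °C to rt; then AcOH, H2O
Reagents that add atoms: carbon disulfide, S=C=S
Why: Base-mediated condensation of an o-hydroxyaryl ketone with carbon disulfide, in which the enolate is C-dithiocarboxylated to 5 and the phenoxide then attacks the thiocarbonyl carbon with loss of hydrosulfide, closing ring C with the prenyl group already at C3.

Step 4
Reactants: 6 4-hydroxy-7-methoxy-5-(methoxymethoxy)-3-(3-methylbut-2-enyl)chromene-2-thione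
Product: 7 7-methoxy-5-(methoxymethoxy)-3-(3-methylbut-2-enyl)-2-(methylsulfanyl)chromen-4-one
Conditions: MeI (1.1 equiv), K2CO3, acetone, rt
Reagents that add atoms: iodomethane (MeI), CI
Why: S-alkylation of the ambident thione-enolate, in which the soft sulfur terminus takes the soft electrophile and the ring tautomerises to the 2-(methylsulfanyl)chromen-4-one.

Step 5
Reactants: 8 dimethyl squarate (3,4-dimethoxycyclobut-3-ene-1,2-dione)
Product: 10 3-methoxycyclobut-3-ene-1,2-dione (methyl semisquarate), via 4-hydroxy-2,3-dimethoxycyclobut-2-enone 9 (not isolated)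
Conditions: LiAlH(O-t-Bu)3 (1.05 equiv), THF, −78 °C; then conc. HCl, CH2Cl2, 0 °C; used at once
Reagents that add atoms: none
Why: Selective 1,2-hydride reduction of one of the two equivalent carbonyls by a bulky, mild aluminium hydride, followed by acid-promoted allylic transposition with loss of methanol (ionisation of the carbinol to a methoxy-stabilised cyclobutenyl cation, hydration at the distal methoxy-bearing carbon and collapse of the hemiketal), which is the established route to alkyl semisquarates.

Step 6
Reactants: 11 (E)-1,2-bis(tributylstannyl)ethene; 10 3-methoxycyclobut-3-ene-1,2-dione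
Product: 13 rac-4-hydroxy-3-methoxy-4-[(E)-2-(tributylstannyl)ethenyl]cyclobut-2-en-1-one, via (E)-2-(tributylstannyl)ethenyllithium 12 (not isolated)
Conditions: n-BuLi (1.0 equiv), THF, −78 °C; then cannulated into 10 (1.1 equiv), THF, −78 °C; aq. NH4Cl, −78 °C
Reagents that add atoms: none
Why: Tin–lithium exchange with retention of alkene geometry followed by 1,2-addition of the alkenyllithium to the more electrophilic carbonyl of 10 (the one next to the methoxy-bearing carbon, since the other is deactivated as a vinylogous ester); the carbinol stereocenter forms as a racemate and is erased in step 8.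

Step 7
Reactants: 7 7-methoxy-5-(methoxymethoxy)-3-(3-methylbut-2-enyl)-2-(methylsulfanyl)chromen-4-one; 13 rac-4-hydroxy-3-methoxy-4-[(E)-2-(tributylstannyl)ethenyl]cyclobut-2-en-1-one
Product: 14 rac-2-[(E)-2-(1-hydroxy-2-methoxy-4-oxocyclobut-2-enyl)ethenyl]-7-methoxy-5-(methoxymethoxy)-3-(3-methylbut-2-enyl)chromen-4-one
Conditions: Pd(PPh3)4 (5 mol %), Cu(O2CC6H3(OH)Me) (3-methylsalicylate of monovalent copper, 2.2 equiv), THF, 45 °C, Ar
Reagents that add atoms: none
Why: Liebeskind–Srogl-type thioether–organostannane cross-coupling, in which the copper carboxylate activates the C2–SMe bond of the vinylogous thioester for oxidative addition to zerovalent palladium and takes up thiolate and tin, so the coupling should run without base, with retention of the E geometry and below the temperature at which the cyclobutenone opens.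

Step 8
Reactants: 14 rac-2-[(E)-2-(1-hydroxy-2-methoxy-4-oxocyclobut-2-enyl)ethenyl]-7-methoxy-5-(methoxymethoxy)-3-(3-methylbut-2-enyl)chromen-4-one
Product: 17 2-(2,5-dihydroxy-4-methoxyphenyl)-7-methoxy-5-(methoxymethoxy)-3-(3-methylbut-2-enyl)chromen-4-one, via dienylketene 15 (not isolated), via cyclohexadienone 16 (not isolated)
Conditions: PhMe (degassed, 0.01 M), 100 °C, Ar; product kept under Ar
Reagents that add atoms: none
Why: Heating opens the cyclobutenone by conrotatory 4π electrocyclic cleavage of the bond between the carbonyl carbon and the carbinol carbon, giving dienylketene 15. The hydroxyl group, as the donor, rotates outward, so the alkenyl arm turns inward and lies cis to the ketenyl group. The ketene–enol–alkene triene then undergoes thermal disrotatory 6π electrocyclization, which joins the ketene carbon (future C2') to the alkene carbon carrying the chromone (future C1') and closes ring B as cyclohexadienone 16, and enolization aromatizes this to hydroquinone 17. The closest known reaction is the Moore ring expansion of 4-alkenyl-4-hydroxycyclobutenones to hydroquinones. The carbinol stereocenter of 14 and the transient sp3 carbon of 16 are both lost, so no stereocenter has to be controlled. The step needs the three ring-B oxygens in the right places and ring closure in preference to capture of the ketene by the hydroxyl group: the first is fixed by the constitution of 14 (ketone oxygen to C2', carbinol oxygen to C5', methoxy to C4'), the second by the cis alkenyl arm, high dilution and the absence of acid, base or nucleophiles.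

Step 9
Reactants: 17 2-(2,5-dihydroxy-4-methoxyphenyl)-7-methoxy-5-(methoxymethoxy)-3-(3-methylbut-2-enyl)chromen-4-one
Product: 18 artoindonesianin Q, 2-(2,5-dihydroxy-4-methoxyphenyl)-5-hydroxy-7-methoxy-3-(3-methylbut-2-enyl)chromen-4-one
Conditions: HCl (1 M in MeOH, degassed), THF, 40 °C, Ar
Reagents that add atoms: none
Why: Acid-catalysed cleavage of an aryl methoxymethyl acetal by transacetalisation to methanol, which is fast for the acetal peri to the chromone carbonyl and should leave the methyl ethers, the prenyl alkene and the hydroquinone (stable to acid under argon) untouched.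

**Compound list**

1 | 1-(2,6-dihydroxy-4-methoxyphenyl)ethanone | CC(=O)c1c(O)cc(OC)cc1O | starting material
2 | 1-[2-hydroxy-4-methoxy-6-(methoxymethoxy)phenyl]ethanone | CC(=O)c1c(O)cc(OC)cc1OCOC | intermediate
3 | prenyl bromide (1-bromo-3-methylbut-2-ene) | CC(C)=CCBr | starting material
4 | 1-[2-hydroxy-4-methoxy-6-(methoxymethoxy)phenyl]-5-methylhex-4-en-1-one | CC(C)=CCCC(=O)c1c(O)cc(OC)cc1OCOC | intermediate
5 | rac-2-[2-hydroxy-4-methoxy-6-(methoxymethoxy)benzoyl]-5-methylhex-4-enedithioic acid (present as its potassium salt, formed in the flask) | CC(C)=CCC(C(=S)S)C(=O)c1c(O)cc(OC)cc1OCOC | intermediate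
6 | 4-hydroxy-7-methoxy-5-(methoxymethoxy)-3-(3-methylbut-2-enyl)chromene-2-thione | COCOc1cc(OC)cc2oc(=S)c(CC=C(C)C)c(O)c12 | intermediate
7 | 7-methoxy-5-(methoxymethoxy)-3-(3-methylbut-2-enyl)-2-(methylsulfanyl)chromen-4-one | COCOc1cc(OC)cc2oc(SC)c(CC=C(C)C)c(=O)c12 | intermediate
8 | dimethyl squarate (3,4-dimethoxycyclobut-3-ene-1,2-dione) | COC1=C(OC)C(=O)C1=O | starting material
9 | rac-4-hydroxy-2,3-dimethoxycyclobut-2-en-1-one (formed in the flask) | COC1=C(OC)C(O)C1=O | intermediate
10 | 3-methoxycyclobut-3-ene-1,2-dione (methyl semisquarate) | COC1=CC(=O)C1=O | intermediate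
11 | (E)-1,2-bis(tributylstannyl)ethene | CCCC[Sn](CCCC)(CCCC)/C=C/[Sn](CCCC)(CCCC)CCCC | starting material
12 | (E)-2-(tributylstannyl)ethenyllithium (formed in the flask) | [Li]/C=C/[Sn](CCCC)(CCCC)CCCC | intermediate
13 | rac-4-hydroxy-3-methoxy-4-[(E)-2-(tributylstannyl)ethenyl]cyclobut-2-en-1-one | COC1=CC(=O)C1(O)/C=C/[Sn](CCCC)(CCCC)CCCC | intermediate
14 | rac-2-[(E)-2-(1-hydroxy-2-methoxy-4-oxocyclobut-2-enyl)ethenyl]-7-methoxy-5-(methoxymethoxy)-3-(3-methylbut-2-enyl)chromen-4-one | COCOc1cc(OC)cc2oc(/C=C/C3(O)C(OC)=CC3=O)c(CC=C(C)C)c(=O)c12 | intermediate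
15 | 2-[(1E,3Z)-3-hydroxy-4-methoxy-6-oxohexa-1,3,5-trienyl]-7-methoxy-5-(methoxymethoxy)-3-(3-methylbut-2-enyl)chromen-4-one (dienylketene, formed in the flask) | COCOc1cc(OC)cc2oc(/C=C/C(O)=C(OC)\C=C=O)c(CC=C(C)C)c(=O)c12 | intermediate
16 | rac-2-(3-hydroxy-4-methoxy-6-oxocyclohexa-2,4-dien-1-yl)-7-methoxy-5-(methoxymethoxy)-3-(3-methylbut-2-enyl)chromen-4-one (formed in the flask) | COCOc1cc(OC)cc2oc(C3C=C(O)C(OC)=CC3=O)c(CC=C(C)C)c(=O)c12 | intermediate
17 | 2-(2,5-dihydroxy-4-methoxyphenyl)-7-methoxy-5-(methoxymethoxy)-3-(3-methylbut-2-enyl)chromen-4-one | COCOc1cc(OC)cc2oc(-c3cc(O)c(OC)cc3O)c(CC=C(C)C)c(=O)c12 | intermediate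
18 | artoindonesianin Q, 2-(2,5-dihydroxy-4-methoxyphenyl)-5-hydroxy-7-methoxy-3-(3-methylbut-2-enyl)chromen-4-one | COc1cc(O)c2c(=O)c(CC=C(C)C)c(-c3cc(O)c(OC)cc3O)oc2c1 | target

**Step count**

Total: 9 steps. Longest linear sequence: 7 steps (steps 1, 2, 3, 4, 7, 8, 9); steps 5 and 6 form the second branch.

**Steps most likely to fail**

1. Step 8. The ketene may be captured by the neighbouring hydroxyl (lactone formation) or by a second molecule faster than the electron-poor, chromone-bearing alkene closes the six-membered ring, and the hydroquinone may be lost to air oxidation during isolation. Fallback: ring B is brought in as an intact arene. The fallback sets out from 7. The same palladium/copper thioether coupling, now with commercial 2,4,5-trimethoxyphenylboronic acid (Pd2(dba)3, tri(2-furyl)phosphine, Cu(O2CC4H3S), THF, 50 °C), should give 7-methoxy-5-(methoxymethoxy)-3-(3-methylbut-2-enyl)-2-(2,4,5-trimethoxyphenyl)chromen-4-one F1. Oxidative demethylation of its para-dimethoxy pair with (NH4)2Ce(NO3)6 in MeCN/H2O at 0 °C should give 2-methoxy-5-[7-methoxy-5-(methoxymethoxy)-3-(3-methylbut-2-enyl)-4-oxochromen-2-yl]cyclohexa-2,5-diene-1,4-dione F2. Reduction with Na2S2O4 (EtOAc/H2O, Ar) comes back to the route at 17.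

2. Step 7. The alkenylstannane may be protodestannylated or homocoupled by copper, the strained tertiary carbinol may open through a metal alkoxide (β-carbon elimination), or 13 may ring-expand before the C–C bond is made. Fallback: the carbinol is made last. The fallback sets out from 7, 11 and 10. Coupling of 7 with an excess of 11 under the conditions of step 7 should give 7-methoxy-5-(methoxymethoxy)-3-(3-methylbut-2-enyl)-2-[(E)-2-(tributylstannyl)ethenyl]chromen-4-one F3. Iododestannylation (I2, 1.0 equiv, CH2Cl2, −78 to 0 °C) should give 2-[(E)-2-iodoethenyl]-7-methoxy-5-(methoxymethoxy)-3-(3-methylbut-2-enyl)chromen-4-one F4. Iodine–magnesium exchange (i-PrMgCl·LiCl, THF, −78 to −40 °C), which the hindered 5-alkoxychromone carbonyl should tolerate at this temperature, should give the alkenylmagnesium chloride 2-[(E)-2-(chloromagnesio)ethenyl]-7-methoxy-5-(methoxymethoxy)-3-(3-methylbut-2-enyl)chromen-4-one F5. Its addition to 10 at −78 °C comes back to the route at 14.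

3. Step 6. The tin–lithium exchange may be incomplete or twofold, the basic vinyllithium may attack the methoxy-bearing carbon (addition–elimination) or the vinylogous ester carbonyl, and labile 10 may decompose during the addition. Fallback: the two carbons are added as an alkyne and tin is put on afterwards. The fallback sets out from 10. HC≡CMgBr (THF, −78 °C) should give rac-4-ethynyl-4-hydroxy-3-methoxycyclobut-2-en-1-one F6. Palladium-catalysed syn-hydrostannation (Bu3SnH, PdCl2(PPh3)2 2 mol %, THF, 0 °C), which places tin at the terminal carbon of a tertiary propargylic alcohol, comes back to the route at 13.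

**Further compounds**

F1 | step 8 | 7-methoxy-5-(methoxymethoxy)-3-(3-methylbut-2-enyl)-2-(2,4,5-trimethoxyphenyl)chromen-4-one | COCOc1cc(OC)cc2oc(-c3cc(OC)c(OC)cc3OC)c(CC=C(C)C)c(=O)c12
F2 | step 8 | 2-methoxy-5-[7-methoxy-5-(methoxymethoxy)-3-(3-methylbut-2-enyl)-4-oxochromen-2-yl]cyclohexa-2,5-diene-1,4-dione | COCOc1cc(OC)cc2oc(C3=CC(=O)C(OC)=CC3=O)c(CC=C(C)C)c(=O)c12
F3 | step 7 | 7-methoxy-5-(methoxymethoxy)-3-(3-methylbut-2-enyl)-2-[(E)-2-(tributylstannyl)ethenyl]chromen-4-one | COCOc1cc(OC)cc2oc(/C=C/[Sn](CCCC)(CCCC)CCCC)c(CC=C(C)C)c(=O)c12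
F4 | step 7 | 2-[(E)-2-iodoethenyl]-7-methoxy-5-(methoxymethoxy)-3-(3-methylbut-2-enyl)chromen-4-one | COCOc1cc(OC)cc2oc(/C=C/I)c(CC=C(C)C)c(=O)c12
F5 | step 7 | 2-[(E)-2-(chloromagnesio)ethenyl]-7-methoxy-5-(methoxymethoxy)-3-(3-methylbut-2-enyl)chromen-4-one | COCOc1cc(OC)cc2oc(/C=C/[Mg]Cl)c(CC=C(C)C)c(=O)c12
F6 | step 6 | rac-4-ethynyl-4-hydroxy-3-methoxycyclobut-2-en-1-one | COC1=CC(=O)C1(O)C#C
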